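The data come from a simulation for an exercise; the scatter is artificial.

Within 40 h we want the most single product from the flask, so we keep books on its substrate, the limiting reagent, with 1.80 equivalents of partner against it.

| setting | dusk | dawn | midnight | flask |
|---|---|---|---|---|
| substrate | 46 mM | 73 mM | 33 mM | 33 mM |
| partner | 59.4 mM | 59.4 mM | 120 mM | 59.4 mM |
| remark | run made earlier | run made earlier | run made earlier |  |
| time |  |  |  | 40 h |

| run | time / h | single product / % | double product / % |
|---|---|---|---|
| dusk | 2.00 | 38.0 | 0.9 |
| dusk | 5.00 | 45.8 | 1.2 |
| dusk | 12.0 | 44.8 | 6.3 |
| dusk | 30.0 | 36.8 | 15.0 |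
| dawn | 2.00 | 27.5 | 0.1 |
| dawn | 5.00 | 37.2 | 1.4 |
| dawn | 12.0 | 36.3 | 5.7 |
| dawn | 30.0 | 31.7 | 9.6 |
| midnight | 2.00 | 61.8 | 4.5 |
| midnight | 5.00 | 64.3 | 10.8 |
| midnight | 12.0 | 51.0 | 26.2 |
| midnight | 30.0 | 28.1 | 45.8 |

(readings scatter by 1 percentage point)

* the best time, 40 h at the latest, for single product
* the amount of single product, in percent of the substrate charged, at that time

- the earlier runs were read with a standard deviation of 1 percentage point

Each substrate charged is entered once: in single product, in double product, or as missing. In the dusk run the first two entries sum to 51.1% at 12.0 h and 51.8% at 30.0 h. Between those two dusk readings single product falls by 8 points and double product rises by 8.7 points, so the dusk sum stays level within the scatter. We call the mean of those two sums the captured share: dusk 51.4%, dawn 41.6%, midnight 75.5%.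

Divide missing by captured, then by the charge ratio of substrate to partner, and the runs read 1.22, 1.14 and 1.18. This is our loss number, with a mean reading of 1.18.

The flask's charge ratio of 0.556 then gives 0.655 missing per captured, so we enter 60.4% captured and 39.6% missing. Double product is paid from the captured share. The dusk run, with the same partner charge, read its most single product at 5.00 h and had 6.3% of double product at 12.0 h. We expect the peak between those two times and charge that amount, which leaves 54.1%.

The forecast, reading “a reversible first step”, gave 49% at 4.8 h, lower than our figure and earlier than the two times between which we expect the peak.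

The flask gives 53.2% at 7.56 h.

    partner + single product → double product (k = 0.390 M⁻¹ h⁻¹)
    partner → decomposition product (k = 1.20 × 10⁻⁴ h⁻¹)
    substrate + partner → single product (k = 8.50 M⁻¹ h⁻¹)
    2 substrate → homo dimer (k = 10.0 M⁻¹ h⁻¹)

In the flask, the conversion of 2 substrate into homo dimer has half its turnover up to 40 h behind it by 0.465 h, against 17.1 h for the conversion of partner + single product into double product, and at 40.0 h single and double product together hold 61.0% while homo dimer, which counts as two substrate, holds 39.0%, where the loss number had entered 60.4% captured and 39.6% missing. For the neighbour flask with 56 mM of substrate, the loss number enters 47.4% captured, and at 40.0 h that flask holds 48.2% in single and double product.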